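**Retrosynthetic overview**
- The diacetate comes from a tetraol by acetylation of its two primary alcohols; the E C9=C10 alkene comes from cross-metathesis of a homoallylic tertiary alcohol with (R)-2-methylbut-3-ene-1,2-diol, itself made from isoprene monoxide by Pd-catalysed asymmetric hydration.
- The ring alkene, the CH2OH group and the C4 configuration come together from a base-induced opening of a spiro-epoxide on the still symmetric cyclohexane (proposed new step); the epoxide comes from the ketone and a sulfoxonium ylide.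
- Key step: the C7 carbinol, the C4–C7 bond and the C8–C9 bond come from a Pd-induced 1,2-shift of the cyclohexyl carbon from boron to carbon in an isopropenyl boron ate complex (conjunctive coupling with vinyl bromide), then C–B oxidation.
- Building blocks: 4-bromocyclohexanone as its ethylene ketal, isopropenylboronic acid as its pinacol ester, vinyl bromide, isoprene monoxide.
- Rings: the only ring is bought as the cyclohexane of the bromo ketal; no ring is formed, it is desymmetrised late, after the 1,2-shift.

Atom labels (target): ring C1 (bears CH2OAc), C2 (=CH), C3, C4 (stereocentre), C5, C6; side chain C7 (ring-bound carbinol), C8, C9=C10, C11 (second carbinol), C12 (CH2OAc).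

Assumption: any enantiomer named for a chiral ligand or base is the one expected to give the drawn configuration; if the sense of induction proves opposite, its mirror image is used.

MandyPhos here means 1,1'-bis[bis(4-methoxy-3,5-dimethylphenyl)phosphino]-2,2'-bis[(S)-α-(dimethylamino)benzyl]ferrocene, (Rp,Rp) form.

**Step 1**
Reactants: 1 2-methyl-2-vinyloxirane (isoprene monoxide, racemic)
Product: 2 (R)-2-methylbut-3-ene-1,2-diol
Conditions: Pd2(dba)3·CHCl3 (1 mol%), (S,S)-DACH-naphthyl Trost ligand (3 mol%), Et3B (1 mol%), NaHCO3, CH2Cl2/H2O, rt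
Reagents that add atoms: water, O (delivered through hydrogen carbonate)
Why: Pd-catalysed dynamic kinetic asymmetric allylic substitution (Trost type), in which both enantiomers of 1 ionise to equilibrating π-allylpalladium species and the boron-bound hydrogen carbonate oxygen attacks the tertiary terminus of one of them, setting C11 as R before the carbonate hydrolyses to the diol.

**Step 2**
Reactants: 3 8-bromo-1,4-dioxaspiro[4.5]decane (4-bromocyclohexanone ethylene ketal); 4 2-isopropenyl-4,4,5,5-tetramethyl-1,3,2-dioxaborolane (isopropenylboronic acid pinacol ester); 5 bromoethene (vinyl bromide)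
Product: 9 (S)-2-(1,4-dioxaspiro[4.5]decan-8-yl)pent-4-en-2-ol, via Grignard reagent 6 (not isolated), via boron ate complex 7 (not isolated), via tertiary boronic ester 8 (not isolated)
Conditions: Mg, THF, 40 °C; then 4, 0 °C to rt; then 5, Pd(OAc)2 (2 mol%), (Rp,Rp)-MandyPhos (2.4 mol%), NaOTf, THF/DMSO, 60 °C; then NaOH, H2O2, 0 °C to rt
Reagents that add atoms: hydrogen peroxide, OO
Why: Key 1,2-shift (Pd-catalysed conjunctive cross-coupling), in which the cationic divalent vinylpalladium–MandyPhos complex binds one face of the isopropenyl group of 7 and triggers an anti 1,2-metallate shift of the ring carbon from boron to C7, reductive elimination forms C8–C9 and the C–B bond is oxidised with retention, so the ligand sets C7 as S (8 is R only because boron ranks lowest).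

**Step 3**
Reactants: 9 (S)-2-(1,4-dioxaspiro[4.5]decan-8-yl)pent-4-en-2-ol
Product: 10 (S)-4-(2-hydroxypent-4-en-2-yl)cyclohexan-1-one
Conditions: 1 M HCl, THF, rt
Reagents that add atoms: water, O
Why: Acid-catalysed acetal hydrolysis, which the tertiary alcohol and the terminal alkene tolerate in dilute acid at room temperature and which touches no stereocentre.

**Step 4**
Reactants: 10 (S)-4-(2-hydroxypent-4-en-2-yl)cyclohexan-1-one
Product: 11 (S)-2-(cis-1-oxaspiro[2.5]octan-6-yl)pent-4-en-2-ol (epoxide oxygen axial, cis to the equatorial side chain)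
Conditions: Me3S(O)I (2.5 equiv), NaH (2.6 equiv), DMSO, rt to 50 °C
Reagents that add atoms: trimethylsulfoxonium iodide, C[S+](C)(C)=O.[I-]
Why: Corey–Chaykovsky epoxidation, in which the sulfoxonium ylide adds reversibly and closes through the betaine with the new C–C bond equatorial, giving the single spiro-epoxide with axial oxygen while the tertiary alkoxide is a spectator.

**Step 5**
Reactants: 11 (S)-2-(cis-1-oxaspiro[2.5]octan-6-yl)pent-4-en-2-ol
Product: 12 (S)-2-[(R)-4-(hydroxymethyl)cyclohex-3-en-1-yl]pent-4-en-2-ol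
Conditions: 2-(pyrrolidin-1-ylmethyl)pyrrolidine (3.3 equiv, using the enantiomer that gives 12), n-BuLi (3.2 equiv), THF, 0 °C to rt; then H2O
Reagents that add atoms: none
Why: Proposed new method: enantiotopos-selective β-eliminative isomerisation of a prochiral exocyclic (spiro) epoxide by a chiral lithium amide, in which the chelating amide binds the axial epoxide oxygen and, through a six-membered syn transition state, removes the equatorial β-hydrogen of only one of the two flanking ring CH2 groups (their O–C–C–H dihedrals are mirror images, +60° and −60°), so the ring alkene, the CH2OH group and the R configuration at C4 arise together; the closest known reactions are the chiral lithium amide rearrangement of meso-epoxides to allylic alcohols and the enantioselective deprotonation of 4-substituted cyclohexanones.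

**Step 6**
Reactants: 12 (S)-2-[(R)-4-(hydroxymethyl)cyclohex-3-en-1-yl]pent-4-en-2-ol; 2 (R)-2-methylbut-3-ene-1,2-diol (4 equiv)
Product: 13 (2R,3E,6S)-6-[(R)-4-(hydroxymethyl)cyclohex-3-en-1-yl]-2-methylhept-3-ene-1,2,6-triol
Conditions: second-generation Hoveyda–Grubbs catalyst RuCl2(H2IMes)(=CH-C6H4-2-OiPr) (2 × 5 mol%), 1,4-benzoquinone (10 mol%), CH2Cl2, 40 °C
Reagents that add atoms: none
Why: Olefin cross-metathesis between the unhindered terminal alkene of 12 and the slowly homodimerising tertiary allylic alcohol 2 used in excess, E-selective because of the fully substituted carbinol next to the new alkene, with the trisubstituted ring alkene inert and no stereocentre touched.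

**Step 7**
Reactants: 13 (2R,3E,6S)-6-[(R)-4-(hydroxymethyl)cyclohex-3-en-1-yl]-2-methylhept-3-ene-1,2,6-triol
Product: 14 [(4R)-4-[(2S,4E,6R)-7-acetoxy-2,6-dihydroxy-6-methylhept-4-en-2-yl]cyclohex-1-en-1-yl]methyl acetate (CNP0422578.1)
Conditions: Ac2O (2.3 equiv), pyridine, CH2Cl2, 0 °C
Reagents that add atoms: acetic anhydride, CC(=O)OC(C)=O
Why: Chemoselective O-acetylation of the two primary alcohols, since the two tertiary alcohols do not acylate under these mild conditions.

**Compound list**
1 | 2-methyl-2-vinyloxirane (isoprene monoxide, racemic) | CC1(C=C)CO1 | starting material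
2 | (R)-2-methylbut-3-ene-1,2-diol | C=C[C@@](C)(O)CO | intermediate
3 | 8-bromo-1,4-dioxaspiro[4.5]decane (4-bromocyclohexanone ethylene ketal) | BrC1CCC2(CC1)OCCO2 | starting material
4 | 2-isopropenyl-4,4,5,5-tetramethyl-1,3,2-dioxaborolane (isopropenylboronic acid pinacol ester) | CC(=C)B1OC(C)(C)C(C)(C)O1 | starting material
5 | bromoethene (vinyl bromide) | C=CBr | starting material
6 | (1,4-dioxaspiro[4.5]decan-8-yl)magnesium bromide | Br[Mg]C1CCC2(CC1)OCCO2 | intermediate
7 | bromomagnesium (1,4-dioxaspiro[4.5]decan-8-yl)(isopropenyl)(pinacolato)borate | CC(=C)[B-]1(OC(C)(C)C(C)(C)O1)C1CCC2(CC1)OCCO2.[Mg+]Br | intermediate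
8 | (R)-2-[2-(1,4-dioxaspiro[4.5]decan-8-yl)pent-4-en-2-yl]-4,4,5,5-tetramethyl-1,3,2-dioxaborolane | C=CC[C@](C)(B1OC(C)(C)C(C)(C)O1)C1CCC2(CC1)OCCO2 | intermediate
9 | (S)-2-(1,4-dioxaspiro[4.5]decan-8-yl)pent-4-en-2-ol | C=CC[C@](C)(O)C1CCC2(CC1)OCCO2 | intermediate
10 | (S)-4-(2-hydroxypent-4-en-2-yl)cyclohexan-1-one | C=CC[C@](C)(O)C1CCC(=O)CC1 | intermediate
11 | (S)-2-(cis-1-oxaspiro[2.5]octan-6-yl)pent-4-en-2-ol (epoxide O cis to the side chain) | C=CC[C@](C)(O)[C@@H]1CC[C@]2(CC1)CO2 | intermediate
12 | (S)-2-[(R)-4-(hydroxymethyl)cyclohex-3-en-1-yl]pent-4-en-2-ol | OCC1=CC[C@H]([C@@](C)(O)CC=C)CC1 | intermediate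
13 | (2R,3E,6S)-6-[(R)-4-(hydroxymethyl)cyclohex-3-en-1-yl]-2-methylhept-3-ene-1,2,6-triol | OCC1=CC[C@H]([C@@](C)(O)C/C=C/[C@@](C)(O)CO)CC1 | intermediate
14 | [(4R)-4-[(2S,4E,6R)-7-acetoxy-2,6-dihydroxy-6-methylhept-4-en-2-yl]cyclohex-1-en-1-yl]methyl acetate | CC(=O)OCC1=CC[C@H]([C@@](C)(O)C/C=C/[C@@](C)(O)COC(C)=O)CC1 | target

**Totals**
Total step count: 7. Longest linear sequence: 6 (steps 2 to 7; step 1 is the side branch).

**Steps most likely to fail**

Step 5 (the proposed new desymmetrisation; the level and sense of selection between the two ring CH2 groups are untested, and α-lithiation of the epoxide CH2 may compete). The fallback uses known chemistry, sets out from 10 and comes back at 12. Ketone 10, as its lithium alkoxide, is deprotonated enantioselectively with lithium (S,S)-bis(1-phenylethyl)amide and LiCl in THF at −78 °C, and the enolate is trapped with PhNTf2 to give (R)-4-[(S)-2-hydroxypent-4-en-2-yl]cyclohex-1-en-1-yl trifluoromethanesulfonate F1. Stille coupling of F1 with (tributylstannyl)methanol (Pd(PPh3)4, a zerovalent palladium catalyst, LiCl, dioxane, 100 °C) installs the CH2OH group and gives 12.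

Step 2 (a secondary alkyl group must migrate to build a congested tertiary boronic ester; direct Suzuki coupling of the isopropenyl group or low enantioselectivity are the likely failures). The fallback sets out from 3 through Grignard reagent 6 and comes back at 9. Reagent 6 is acylated with N-methoxy-N-methylacetamide (THF, 0 °C, aqueous NH4Cl quench) to give the methyl ketone 1-(1,4-dioxaspiro[4.5]decan-8-yl)ethan-1-one F2. F2 is then allylated enantioselectively with B-allyl-1,3,2-dioxaborinane and 3,3'-dibromo-BINOL as catalyst (t-BuOH, toluene, rt) to give 9, so that the carbinol is made by carbonyl addition and not by a 1,2-shift.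

Step 6 (late union of two polyols; the allylic partner carries a fully substituted carbon next to the alkene and may react slowly). The fallback avoids metathesis by bringing the C9–C12 fragment in as the electrophile of the key step; it sets out from 2 and comes back at 13.
- Diol 2 is converted with 2,2-dimethoxypropane and PPTS into (R)-2,2,4-trimethyl-4-vinyl-1,3-dioxolane F3.
- Ozonolysis (O3, CH2Cl2, −78 °C, then Me2S) gives (S)-2,2,4-trimethyl-1,3-dioxolane-4-carbaldehyde F4.
- Takai olefination (CrCl2, CHI3, THF) gives (R)-4-[(E)-2-iodoethenyl]-2,2,4-trimethyl-1,3-dioxolane F5.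
- F5 replaces 5 in the coupling with ate complex 7 under the step 2 conditions and gives, after oxidation, (S,E)-2-(1,4-dioxaspiro[4.5]decan-8-yl)-5-[(R)-2,2,4-trimethyl-1,3-dioxolan-4-yl]pent-4-en-2-ol F6.
- 1 M HCl in THF removes both acetals to give 4-[(2S,4E,6R)-2,6,7-trihydroxy-6-methylhept-4-en-2-yl]cyclohexan-1-one F7.
- The ylide of step 4 (extra equivalents for the three hydroxyls) gives (2R,3E,6S)-2-methyl-6-(cis-1-oxaspiro[2.5]octan-6-yl)hept-3-ene-1,2,6-triol F8.
- The lithium amide of step 5 (extra equivalents) converts F8 into 13.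

**Further compounds**
F1 | step 5 | (R)-4-[(S)-2-hydroxypent-4-en-2-yl]cyclohex-1-en-1-yl trifluoromethanesulfonate | FC(F)(F)S(=O)(=O)OC1=CC[C@H]([C@@](C)(O)CC=C)CC1
F2 | step 2 | 1-(1,4-dioxaspiro[4.5]decan-8-yl)ethan-1-one | CC(=O)C1CCC2(CC1)OCCO2
F3 | step 6 | (R)-2,2,4-trimethyl-4-vinyl-1,3-dioxolane | C=C[C@@]1(C)OC(C)(C)OC1
F4 | step 6 | (S)-2,2,4-trimethyl-1,3-dioxolane-4-carbaldehyde | O=C[C@@]1(C)OC(C)(C)OC1
F5 | step 6 | (R)-4-[(E)-2-iodoethenyl]-2,2,4-trimethyl-1,3-dioxolane | I/C=C/[C@@]1(C)OC(C)(C)OC1
F6 | step 6 | (S,E)-2-(1,4-dioxaspiro[4.5]decan-8-yl)-5-[(R)-2,2,4-trimethyl-1,3-dioxolan-4-yl]pent-4-en-2-ol | C1COC2(O1)CCC(CC2)[C@@](C)(O)C/C=C/[C@@]3(C)OC(C)(C)OC3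
F7 | step 6 | 4-[(2S,4E,6R)-2,6,7-trihydroxy-6-methylhept-4-en-2-yl]cyclohexan-1-one | O=C1CCC(CC1)[C@@](C)(O)C/C=C/[C@@](C)(O)CO
F8 | step 6 | (2R,3E,6S)-2-methyl-6-(cis-1-oxaspiro[2.5]octan-6-yl)hept-3-ene-1,2,6-triol | OC[C@](C)(O)/C=C/C[C@](C)(O)[C@@H]1CC[C@]2(CC1)CO2
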